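## Retrosynthetic overview
1. Target 12 comes from para-oxidation (C4–H to C=O) of phenol 11. No ring is built: the single six-membered ring is carried intact from 2-methoxy-5-methylphenol (8).
2. Phenol 11 is disconnected at C1′–C2′ into salicyl alcohol 10 and (E)-alkenylboronic acid 7, joined by a boron-tethered o-quinone-methide 1,4-alkenyl shift (the proposed new step).
3. Diol 10 comes from ortho-formylation and reduction of 8; C6 is its only free ortho position, so ring regiochemistry is fixed.
4. Boronic acid 7 comes from vinyl iodide 6, made by Zr-catalysed syn-methylalumination of the C48 alkyne 5, which sets the 2′E olefin.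
5. Alkyne 5 comes from solanesyl chloride plus 1-(trimethylsilyl)propyne; natural solanesol (1) supplies the other eight E olefins.

Assumption: the target has no stereocentres, so "single enantiomer" is read as the single all-E geometric isomer (nine E trisubstituted olefins).
Convention: substrates and building blocks are numbered; simple reagents (PCl3, Me3Al, I2, B(OiPr)3, paraformaldehyde, O2, water) are listed with SMILES in each step.

## Route

**Step 1**
Reactants: 1, solanesol (all-E nonaprenol)
Product: 2, solanesyl chloride (all-E)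
Conditions: PCl3, DMF, 0 °C → rt
Reagents that add atoms: phosphorus trichloride, ClP(Cl)Cl
Why: Vilsmeier-type chlorination of the primary allylic alcohol proceeds by SN2 at C1, without allylic transposition or E/Z erosion.

**Step 2**
Reactants: 2, solanesyl chloride; 3, 1-(trimethylsilyl)propyne
Product: 4, TMS-protected C48 alkyne (TMS–C≡C–CH2–solanesyl)
Conditions: 3, n-BuLi, THF, −40 °C; then 2, −40 → 0 °C
Reagents that add atoms: none (all heavy atoms come from 2 and 3)
Why: SN2 alkylation of the silyl-capped propargyl-lithium at the primary allylic chloride (α-attack) forms the C4′–C5′ bond and leaves the eight E olefins untouched.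

**Step 3**
Reactants: 4
Product: 5, terminal C48 alkyne (HC≡C–CH2–solanesyl)
Conditions: K2CO3, MeOH/THF (1:2), rt
Reagents that add atoms: none
Why: Base-mediated protodesilylation of the alkynyl–Si bond; nothing else in the molecule is base-sensitive.

**Step 4**
Reactants: 5
Product: 6, (E)-1-iodo-2-methyl-1-alkene (C49 vinyl iodide)
Conditions: Me3Al (2.5 equiv), Cp2ZrCl2 (0.2 equiv), CH2Cl2, 0 °C → rt; then I2, THF, −30 → 0 °C
Reagents that add atoms: trimethylaluminium, C[Al](C)C; iodine, II
Why: Negishi Zr-catalysed carboalumination adds Me–Al syn across the terminal alkyne (CH3 to the internal carbon, Al to the terminus, typically ≥95:5), and stereoretentive iodinolysis gives the (E)-iodide, setting the 2′,3′-olefin geometry; trisubstituted olefins are inert.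

**Step 5**
Reactants: 6
Product: 7, (E)-2-methyl-1-alkenylboronic acid (C49)
Conditions: t-BuLi (2.1 equiv), Et2O, −78 °C; B(OiPr)3, −78 °C → rt; aq NH4Cl (pH 5–6)
Reagents that add atoms: triisopropyl borate, CC(C)OB(OC(C)C)OC(C)C; water, O
Why: Iodine–lithium exchange and borate quench/hydrolysis both proceed with retention at the sp2 carbon, so the E geometry is carried into the boronic acid.

**Step 6**
Reactants: 8, 2-methoxy-5-methylphenol
Product: 9, 2-hydroxy-3-methoxy-6-methylbenzaldehyde
Conditions: MgCl2, Et3N, (CH2O)n, MeCN, reflux; 1 M HCl work-up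
Reagents that add atoms: paraformaldehyde (as formaldehyde), C=O
Why: Casnati–Skattebøl magnesium-phenoxide formylation is ortho-specific and C6 is the only free ortho position, so the future C1′ carbon is placed between OH and CH3 with no para attack.

**Step 7**
Reactants: 9
Product: 10, 2-(hydroxymethyl)-6-methoxy-3-methylphenol
Conditions: NaBH4, MeOH/THF, 0 °C
Reagents that add atoms: none
Why: Borohydride reduction of the aryl aldehyde gives the saligenin-type 1,3-diol needed to chelate boron.

**Step 8 (key step, new)**
Reactants: 7, alkenylboronic acid; 10, salicyl alcohol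
Product: 11, 2-methoxy-5-methyl-6-(all-E-decaprenyl)phenol
Conditions: PhMe, 4 Å MS, rt, 1 h; then HFIP (PhMe/HFIP 3:1), 2,6-di-tert-butylpyridine (0.2 equiv), 45 °C; aq NaHCO3 work-up
Reagents that add atoms: none (all heavy atoms come from 7 and 10; boron leaves as boric acid)
Why: Proposed new method: a boron-tethered deoxygenative Petasis-type coupling in which 7 and 10 condense to a 2-alkenyl-4H-1,3,2-benzodioxaborin, HFIP-assisted heterolysis of the benzylic C–O bond gives an o-quinone methide whose carbonyl oxygen stays bound to boron, and the resulting tetracoordinate boronate delivers its alkenyl group to the exocyclic CH2 through a six-membered transition state with retention of olefin geometry (rearomatisation drives it, and the phenol stays masked as a borate until work-up, which suppresses chroman formation), so the C1′–C2′ bond forms only at C6 with the E-2′ olefin intact; the closest known reaction types are the Petasis borono-Mannich reaction of salicylaldehydes (same B–O–aryl–C topology, iminium in place of quinone methide), diol-catalysed additions of alkenylboronates to aryl-stabilised o-quinone methides, and Lewis-acid opening of 2-phenyl-benzodioxaborins to o-quinone methides trapped by external nucleophiles, whereas self-transfer of the boron substituent onto an unsubstituted o-quinone methide has not been shown.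

**Step 9**
Reactants: 11
Product: 12, target (2-methoxy-5-methyl-6-(all-E-decaprenyl)-1,4-benzoquinone)
Conditions: Co(salen) (10 mol %), O2 (1 atm), DMF/THF (1:1), rt
Reagents that add atoms: dioxygen, O=O
Why: Salcomine oxidation of a 2,6-disubstituted phenol with a free para position gives the p-quinone by O2 capture of the phenoxyl radical at C4; the isolated trisubstituted olefins are not affected, so all nine E geometries survive.

## Compound list
1 | solanesol, (all-E)-3,7,11,15,19,23,27,31,35-nonamethylhexatriaconta-2,6,10,14,18,22,26,30,34-nonaen-1-ol | OC/C=C(\C)CC/C=C(\C)CC/C=C(\C)CC/C=C(\C)CC/C=C(\C)CC/C=C(\C)CC/C=C(\C)CC/C=C(\C)CCC=C(C)C | starting material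
2 | solanesyl chloride (all-E) | ClC/C=C(\C)CC/C=C(\C)CC/C=C(\C)CC/C=C(\C)CC/C=C(\C)CC/C=C(\C)CC/C=C(\C)CC/C=C(\C)CCC=C(C)C | intermediate
3 | 1-(trimethylsilyl)propyne | CC#C[Si](C)(C)C | starting material
4 | trimethyl[(all-E)-6,10,14,18,22,26,30,34,38-nonamethylnonatriaconta-5,9,13,17,21,25,29,33,37-nonaen-1-yn-1-yl]silane | C[Si](C)(C)C#CCC/C=C(\C)CC/C=C(\C)CC/C=C(\C)CC/C=C(\C)CC/C=C(\C)CC/C=C(\C)CC/C=C(\C)CC/C=C(\C)CCC=C(C)C | intermediate
5 | (all-E)-6,10,14,18,22,26,30,34,38-nonamethylnonatriaconta-5,9,13,17,21,25,29,33,37-nonaen-1-yne | C#CCC/C=C(\C)CC/C=C(\C)CC/C=C(\C)CC/C=C(\C)CC/C=C(\C)CC/C=C(\C)CC/C=C(\C)CC/C=C(\C)CCC=C(C)C | intermediate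
6 | (all-E)-1-iodo-2,6,10,14,18,22,26,30,34,38-decamethylnonatriaconta-1,5,9,13,17,21,25,29,33,37-decaene | I/C=C(\C)CC/C=C(\C)CC/C=C(\C)CC/C=C(\C)CC/C=C(\C)CC/C=C(\C)CC/C=C(\C)CC/C=C(\C)CC/C=C(\C)CCC=C(C)C | intermediate
7 | [(all-E)-2,6,10,14,18,22,26,30,34,38-decamethylnonatriaconta-1,5,9,13,17,21,25,29,33,37-decaen-1-yl]boronic acid | OB(O)/C=C(\C)CC/C=C(\C)CC/C=C(\C)CC/C=C(\C)CC/C=C(\C)CC/C=C(\C)CC/C=C(\C)CC/C=C(\C)CC/C=C(\C)CCC=C(C)C | intermediate
8 | 2-methoxy-5-methylphenol | COc1ccc(C)cc1O | starting material
9 | 2-hydroxy-3-methoxy-6-methylbenzaldehyde | COc1ccc(C)c(C=O)c1O | intermediate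
10 | 2-(hydroxymethyl)-6-methoxy-3-methylphenol | COc1ccc(C)c(CO)c1O | intermediate
11 | 2-methoxy-5-methyl-6-[(all-E)-decaprenyl]phenol | COc1ccc(C)c(C/C=C(\C)CC/C=C(\C)CC/C=C(\C)CC/C=C(\C)CC/C=C(\C)CC/C=C(\C)CC/C=C(\C)CC/C=C(\C)CC/C=C(\C)CCC=C(C)C)c1O | intermediate
12 | 2-methoxy-5-methyl-6-[(all-E)-decaprenyl]-1,4-benzoquinone (CID25010748) | COC1=CC(=O)C(C)=C(C/C=C(\C)CC/C=C(\C)CC/C=C(\C)CC/C=C(\C)CC/C=C(\C)CC/C=C(\C)CC/C=C(\C)CC/C=C(\C)CC/C=C(\C)CCC=C(C)C)C1=O | target

## Summary
Total steps: 9. Longest linear sequence: 7 (steps 1–5, 8, 9, from solanesol).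

Steps most likely to fail:
1. **Step 8 (proposed new boron-tethered alkenyl shift).** Risks are slow ionisation of the primary benzodioxaborin, o-quinone-methide oligomerisation and protodeboronation. Fallback (known chemistry): Negishi–Lipshutz coupling. Generate the alkenylalane directly from alkyne 5 (Me3Al, cat. Cp2ZrCl2) and cross-couple it under Ni(0) catalysis with the TBS-protected benzylic chloride made from 9 (TBSCl; NaBH4; MsCl/LiCl), then remove TBS with TBAF to reach 11.
2. **Step 9 (phenol to p-quinone on the C50 polyene).** Risks are allylic autoxidation and diphenoquinone formation. Fallback: move the oxygenation to the small-molecule stage. Oxidise diol 10 with Fremy's salt to the hydroxymethyl-quinone and reduce it (Na2S2O4) to the hydroquinone, which keeps the saligenin unit; after coupling, the last step is then a mild hydroquinone-to-quinone oxidation (Ag2O or air).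
3. **Step 6 (ortho-formylation at the CH3-flanked site next to a chelating OMe).** Fallback: a Claisen route to 9. O-allylate 8, run the aromatic Claisen rearrangement (only C6 is open), isomerise the allyl group to propenyl (Ru–H), and cleave by ozonolysis (Me2S).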